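## Retrosynthetic overview

- Numbering (germacrane): ring C1–C10; C1=C10 is the E-alkene (methyl on C10), C3 carries the angelate, C4(methyl)–C5 is the cis-fused oxirane, C6 the acetate, C7 the isopropyl group; target = (3S,4R,5S,6R,7S).
- Enabling feature: C6 lies between oxirane carbon C5 and isopropyl carbon C7, so ring bond C6–C7 belongs to an allylic-alcohol retron C6(OH)–C7(iPr)=C8; the cis-oxirane holds its two ring substituents C3 and C6 on one side and pre-folds the open chain.
- Disconnections: esters at C3 and C6 last; C7–H/C8–H by hydrogenation; C6–C7 by intramolecular Nozaki–Hiyama–Kishi coupling of an acyclic epoxy aldehyde with a Z-enol triflate; C8–C9 by ketone enolate alkylation; C3–C4 by alkenyl–aldehyde coupling.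
- Ring order: oxirane first (on the open chain, directed by the C3 hydroxyl), ten-membered carbocycle last.
- Stereo relay: C3 by ligand-controlled coupling; then C4/C5, C6 and C7 each from the centre before it by substrate control.

Key step: step 13

Remark: TBS = tert-butyldimethylsilyl. In the silyl ethers 9–21 the descriptor of C4 (oxirane C2 in the open-chain names) reads S although the spatial arrangement is that of 4R in the target, because O–Si raises the rank of C3; no inversion takes place. For the same reason the formyl-bearing oxirane carbon of 18 reads R.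

## Route

Step 1
Reactants: 1 but-2-yn-1-ol
Product: 3 (Z)-3-iodobut-2-en-1-ol, via cyclic alkenylaluminate 2 (not isolated)
Conditions: NaAlH2(OCH2CH2OMe)2, THF, 0 °C to rt; then I2, THF, −78 to 0 °C
Reagents that add atoms: iodine, [I][I]
Why: Hydroxyl-directed trans-hydroalumination of the propargylic alcohol places aluminium on C3 cis to the CH2O group in a five-membered aluminate, and iodinolysis of the C–Al bond with retention should give the Z-iodoalkene (hydroalumination–iodination).

Step 2
Reactants: 3 (Z)-3-iodobut-2-en-1-ol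
Product: 4 (Z)-tert-butyl[(3-iodobut-2-en-1-yl)oxy]dimethylsilane
Conditions: TBSCl, imidazole, CH2Cl2, 0 °C to rt
Reagents that add atoms: tert-butyldimethylsilyl chloride, CC(C)(C)[Si](C)(C)Cl
Why: Imidazole-promoted silylation of a primary alcohol, which leaves the iodoalkene untouched.

Step 3
Reactants: 5 4-methylpent-3-en-1-ol
Product: 6 4-methylpent-3-enal
Conditions: Dess–Martin periodinane, NaHCO3, CH2Cl2, 0 °C; used at once as a cold solution
Reagents that add atoms: none
Why: Buffered Dess–Martin oxidation should give the β,γ-unsaturated aldehyde without moving the double bond into conjugation.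

Step 4
Reactants: 4 (Z)-tert-butyl[(3-iodobut-2-en-1-yl)oxy]dimethylsilane; 6 4-methylpent-3-enal
Product: 7 (2Z,4S)-1-(TBS-oxy)-3,7-dimethylocta-2,6-dien-4-ol
Conditions: CrCl2 (3 equiv), NiCl2 (2 mol %), N-{2-[(4R)-4-isopropyl-4,5-dihydrooxazol-2-yl]-6-methylphenyl}methanesulfonamide (3.3 equiv; the antipode is used if it is the one that delivers the S carbinol), Et3N (3.3 equiv), THF, rt
Reagents that add atoms: none
Why: Enantioselective Nozaki–Hiyama–Kishi alkenylation, in which nickel activates the C–I bond and the alkenylchromium species adds to the aldehyde inside the chiral oxazoline–sulfonamide ligand sphere, so that C3 is set as S by ligand control while the trisubstituted iodoalkene keeps its Z geometry and the non-basic medium spares the enolisable aldehyde.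

Step 5
Reactants: 7 (2Z,4S)-1-(TBS-oxy)-3,7-dimethylocta-2,6-dien-4-ol
Product: 8 (1S)-1-[(2R,3S)-3-(TBS-oxymethyl)-2-methyloxiran-2-yl]-4-methylpent-3-en-1-ol
Conditions: Ti(OiPr)4 (0.3 equiv), t-BuOOH (decane), 4 Å molecular sieves, CH2Cl2, −20 °C
Reagents that add atoms: tert-butyl hydroperoxide, CC(C)(C)OO
Why: Titanium-alkoxide-directed epoxidation acts only on the allylic C4=C5 alkene, and allylic 1,3-strain between C3 and the cis CH2OTBS group holds H3 in the alkene plane so that oxygen should be delivered to the face carrying the C3 oxygen, which sets C4 and C5 in the threo sense by substrate control from C3.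

Step 6
Reactants: 8 (1S)-1-[(2R,3S)-3-(TBS-oxymethyl)-2-methyloxiran-2-yl]-4-methylpent-3-en-1-ol
Product: 9 TBS ether of 8 at the secondary hydroxyl (1S; oxirane 2S,3S)
Conditions: TBSOTf, 2,6-lutidine, CH2Cl2, −78 °C
Reagents that add atoms: tert-butyldimethylsilyl trifluoromethanesulfonate, CC(C)(C)[Si](C)(C)OS(=O)(=O)C(F)(F)F
Why: Silyl triflate/2,6-lutidine silylation of the hindered secondary epoxy alcohol at low temperature protects O3 for the base steps and keeps the oxirane intact.

Step 7
Reactants: 9 bis-TBS ether (1S; oxirane 2S,3S)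
Product: 10 (2E,5S)-5-(TBS-oxy)-5-[(2S,3S)-3-(TBS-oxymethyl)-2-methyloxiran-2-yl]-2-methylpent-2-en-1-ol
Conditions: SeO2 (0.3 equiv), t-BuOOH (3 equiv), salicylic acid (0.1 equiv), CH2Cl2, rt
Reagents that add atoms: tert-butyl hydroperoxide, CC(C)(C)OO; selenium dioxide (oxygen carrier, re-oxidised in the flask), O=[Se]=O
Why: Riley allylic oxidation (ene reaction, then 2,3-sigmatropic shift) should oxidise the E-methyl group at the more substituted end of the only alkene and give the E-allylic alcohol whose CH2OH carbon becomes C9.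

Step 8
Reactants: 10 E-allylic alcohol
Product: 11 (1S,3E)-5-bromo-1-[(2S,3S)-3-(TBS-oxymethyl)-2-methyloxiran-2-yl]-4-methylpent-3-en-1-yl TBS ether
Conditions: CBr4, PPh3, CH2Cl2, 0 °C
Reagents that add atoms: carbon tetrabromide, BrC(Br)(Br)Br
Why: Appel reaction converts the primary allylic alcohol into the bromide under neutral conditions, without allylic transposition or oxirane opening.

Step 9
Reactants: 11 allylic bromide; 12 3-methylbutan-2-one
Product: 14 (6E,9S)-9-(TBS-oxy)-9-[(2S,3S)-3-(TBS-oxymethyl)-2-methyloxiran-2-yl]-2,6-dimethylnon-6-en-3-one, via lithium enolate 13 (not isolated)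
Conditions: 12, LiN(iPr)2, THF, −78 °C; then 11, DMPU, −78 to −20 °C
Reagents that add atoms: none
Why: The kinetic lithium enolate of the methyl ketone (deprotonation at CH3) is alkylated at the primary allylic bromide in an SN2 reaction, which joins C8 to C9 and brings in C7 with its isopropyl group.

Step 10
Reactants: 14 ketone
Product: 16 (3Z,6E,9S)-9-(TBS-oxy)-9-[(2S,3S)-3-(TBS-oxymethyl)-2-methyloxiran-2-yl]-2,6-dimethylnona-3,6-dien-3-yl trifluoromethanesulfonate, via Z-lithium enolate 15 (not isolated)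
Conditions: LiN(iPr)2 (1.05 equiv), THF–DMPU, −78 °C; then PhNTf2, −78 to 0 °C
Reagents that add atoms: N-phenylbis(trifluoromethanesulfonimide), O=S(=O)(N(c1ccccc1)S(=O)(=O)C(F)(F)F)C(F)(F)F
Why: Kinetic deprotonation at the less substituted α-carbon C8 in the presence of DMPU should give the Z(O)-enolate, and O-triflation fixes it as the Z-enol triflate with the triflate cis to C9 (enolate trapping).

Step 11
Reactants: 16 enol triflate
Product: 17 (3Z,6E,9S)-9-(TBS-oxy)-9-[(2S,3S)-3-(hydroxymethyl)-2-methyloxiran-2-yl]-2,6-dimethylnona-3,6-dien-3-yl trifluoromethanesulfonate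
Conditions: HF·pyridine, pyridine, THF, 0 °C
Reagents that add atoms: none
Why: Buffered HF·pyridine should cleave the unhindered primary silyl ether much faster than the secondary one next to the quaternary oxirane carbon (selective desilylation).

Step 12
Reactants: 17 primary epoxy alcohol
Product: 18 (3Z,6E,9S)-9-(TBS-oxy)-9-[(2S,3R)-3-formyl-2-methyloxiran-2-yl]-2,6-dimethylnona-3,6-dien-3-yl trifluoromethanesulfonate
Conditions: Dess–Martin periodinane, NaHCO3, CH2Cl2, 0 °C
Reagents that add atoms: none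
Why: Dess–Martin oxidation of the primary epoxy alcohol gives the epoxy aldehyde, which cannot epimerise under these buffered conditions and is used directly.

Step 13
Reactants: 18 epoxy aldehyde enol triflate
Product: 19 (1(10)E,7Z)-(3S,4S,5S,6R)-3-(TBS-oxy)-4,5-epoxygermacra-1(10),7-dien-6-ol
Conditions: CrCl2 (10 equiv), NiCl2 (0.1 equiv), degassed DMF–THF (1:1), rt, slow addition of 18 to a final 2 mM
Reagents that add atoms: none
Why: Intramolecular Nozaki–Hiyama–Kishi reaction: zerovalent nickel formed from NiCl2 and CrCl2 inserts into the C7–OTf bond, transmetallation gives the C7 alkenyl species of trivalent chromium with the Z geometry kept, and this adds to the C6 aldehyde. The closest known reactions are chromium-mediated closures of ten-membered germacrane rings at the same C6–C7 bond from aldehydes (4,5-epoxy aldehydes included) and NiCl2/CrCl2 closures of nine- to fourteen-membered carbocycles from alkenyl halides or triflates. The carbocycle is closed in the 10-exo-trig mode (attack on the carbonyl carbon, C=O outside the ring), and slow addition at about 2 mM together with three rigid units in the chain (cis-oxirane, E-alkene, Z-alkenyl metal) should favour closure over intermolecular coupling. The one new stereocentre, C6, is under substrate control: allylic 1,3-strain across the cis-oxirane keeps H3 and the aldehyde hydrogen turned inward, the C3 silyloxy group and the oxirane oxygen occupy one face of the C3–C4–C5–C6 unit, so the tether must bring C7 to the aldehyde from the opposite face with the carbonyl oxygen pointing outward, which should give the 6R carbinol with O6 on the side of the oxirane oxygen. The step needs chemoselective activation of the enol triflate beside the oxirane, the silyl ether and the C1=C10 alkene, which the nickel/chromium couple provides, and face selectivity at the aldehyde, which the C3 centre and the cis-oxirane secure.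

Step 14
Reactants: 19 macrocyclic allylic alcohol
Product: 20 (1(10)E)-(3S,4S,5S,6R,7S)-3-(TBS-oxy)-4,5-epoxygermacr-1(10)-en-6-ol
Conditions: H2 (50 atm), [Rh(nbd)(dppb)]BF4 (5 mol %), CH2Cl2, rt
Reagents that add atoms: none
Why: Hydroxyl-directed hydrogenation with a cationic rhodium diphosphine catalyst: the C6 hydroxyl binds rhodium, allylic 1,3-strain to C9 holds H6 in the plane of the C7=C8 bond, and hydrogen should add to the outer face on which the hydroxyl lies, which sets C7 as S while the undirected C1=C10 alkene is left.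

Step 15
Reactants: 20 C6 alcohol
Product: 21 (1(10)E)-(3S,4S,5S,6R,7S)-3-(TBS-oxy)-4,5-epoxygermacr-1(10)-en-6-yl acetate
Conditions: Ac2O, Et3N, DMAP (cat.), CH2Cl2, 0 °C to rt
Reagents that add atoms: acetic anhydride, CC(=O)OC(C)=O
Why: DMAP-catalysed acetylation of the secondary C6 alcohol, with retention at carbon.

Step 16
Reactants: 21 silyl ether acetate
Product: 22 (1(10)E)-(3S,4R,5S,6R,7S)-6-acetoxy-4,5-epoxygermacr-1(10)-en-3-ol
Conditions: Bu4NF, AcOH (1:1), THF, rt
Reagents that add atoms: none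
Why: Fluoride-mediated desilylation buffered with acetic acid should free the C3 hydroxyl without acyl migration or oxirane opening.

Step 17
Reactants: 22 C3 alcohol; 23 angelic acid ((Z)-2-methylbut-2-enoic acid)
Product: 25 (1(10)E)-(3S,4R,5S,6R,7S)-6-acetoxy-4,5-epoxygermacr-1(10)-en-3-yl (Z)-2-methylbut-2-enoate, via mixed anhydride 24 (not isolated)
Conditions: 23, 2,4,6-trichlorobenzoyl chloride, Et3N, toluene, rt; then 22, 80 °C
Reagents that add atoms: none
Why: Yamaguchi esterification through the mixed anhydride, run without a nucleophilic catalyst so that the Z (angelate) geometry should be kept while the C3 alcohol is acylated.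

## Compound list

1 | but-2-yn-1-ol | CC#CCO | starting material
2 | sodium 2,2-bis(2-methoxyethoxy)-3-methyl-2,5-dihydro-1,2-oxaluminol-2-uide (cyclic alkenylaluminate) | CC1=CCO[Al-]1(OCCOC)OCCOC.[Na+] | intermediate
3 | (Z)-3-iodobut-2-en-1-ol | C/C(I)=C/CO | intermediate
4 | (Z)-tert-butyl[(3-iodobut-2-en-1-yl)oxy]dimethylsilane | C/C(I)=C/CO[Si](C)(C)C(C)(C)C | intermediate
5 | 4-methylpent-3-en-1-ol | CC(C)=CCCO | starting material
6 | 4-methylpent-3-enal | CC(C)=CCC=O | intermediate
7 | (2Z,4S)-1-[(tert-butyldimethylsilyl)oxy]-3,7-dimethylocta-2,6-dien-4-ol | CC(C)=CC[C@H](O)/C(C)=C\CO[Si](C)(C)C(C)(C)C | intermediate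
8 | (1S)-1-[(2R,3S)-3-{[(tert-butyldimethylsilyl)oxy]methyl}-2-methyloxiran-2-yl]-4-methylpent-3-en-1-ol | CC(C)=CC[C@H](O)[C@@]1(C)O[C@H]1CO[Si](C)(C)C(C)(C)C | intermediate
9 | tert-butyl{[(1S)-1-[(2S,3S)-3-{[(tert-butyldimethylsilyl)oxy]methyl}-2-methyloxiran-2-yl]-4-methylpent-3-en-1-yl]oxy}dimethylsilane | CC(C)=CC[C@H](O[Si](C)(C)C(C)(C)C)[C@@]1(C)O[C@H]1CO[Si](C)(C)C(C)(C)C | intermediate
10 | (2E,5S)-5-[(tert-butyldimethylsilyl)oxy]-5-[(2S,3S)-3-{[(tert-butyldimethylsilyl)oxy]methyl}-2-methyloxiran-2-yl]-2-methylpent-2-en-1-ol | OC/C(C)=C/C[C@H](O[Si](C)(C)C(C)(C)C)[C@@]1(C)O[C@H]1CO[Si](C)(C)C(C)(C)C | intermediate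
11 | {[(1S,3E)-5-bromo-1-[(2S,3S)-3-{[(tert-butyldimethylsilyl)oxy]methyl}-2-methyloxiran-2-yl]-4-methylpent-3-en-1-yl]oxy}(tert-butyl)dimethylsilane | BrC/C(C)=C/C[C@H](O[Si](C)(C)C(C)(C)C)[C@@]1(C)O[C@H]1CO[Si](C)(C)C(C)(C)C | intermediate
12 | 3-methylbutan-2-one | CC(=O)C(C)C | starting material
13 | lithium 3-methylbut-1-en-2-olate | C=C(O[Li])C(C)C | intermediate
14 | (6E,9S)-9-[(tert-butyldimethylsilyl)oxy]-9-[(2S,3S)-3-{[(tert-butyldimethylsilyl)oxy]methyl}-2-methyloxiran-2-yl]-2,6-dimethylnon-6-en-3-one | CC(C)C(=O)CC/C(C)=C/C[C@H](O[Si](C)(C)C(C)(C)C)[C@@]1(C)O[C@H]1CO[Si](C)(C)C(C)(C)C | intermediate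
15 | lithium (3Z,6E,9S)-9-[(tert-butyldimethylsilyl)oxy]-9-[(2S,3S)-3-{[(tert-butyldimethylsilyl)oxy]methyl}-2-methyloxiran-2-yl]-2,6-dimethylnona-3,6-dien-3-olate | CC(C)/C(O[Li])=C/C/C(C)=C/C[C@H](O[Si](C)(C)C(C)(C)C)[C@@]1(C)O[C@H]1CO[Si](C)(C)C(C)(C)C | intermediate
16 | (3Z,6E,9S)-9-[(tert-butyldimethylsilyl)oxy]-9-[(2S,3S)-3-{[(tert-butyldimethylsilyl)oxy]methyl}-2-methyloxiran-2-yl]-2,6-dimethylnona-3,6-dien-3-yl trifluoromethanesulfonate | CC(C)/C(OS(=O)(=O)C(F)(F)F)=C/C/C(C)=C/C[C@H](O[Si](C)(C)C(C)(C)C)[C@@]1(C)O[C@H]1CO[Si](C)(C)C(C)(C)C | intermediate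
17 | (3Z,6E,9S)-9-[(tert-butyldimethylsilyl)oxy]-9-[(2S,3S)-3-(hydroxymethyl)-2-methyloxiran-2-yl]-2,6-dimethylnona-3,6-dien-3-yl trifluoromethanesulfonate | CC(C)/C(OS(=O)(=O)C(F)(F)F)=C/C/C(C)=C/C[C@H](O[Si](C)(C)C(C)(C)C)[C@@]1(C)O[C@H]1CO | intermediate
18 | (3Z,6E,9S)-9-[(tert-butyldimethylsilyl)oxy]-9-[(2S,3R)-3-formyl-2-methyloxiran-2-yl]-2,6-dimethylnona-3,6-dien-3-yl trifluoromethanesulfonate | CC(C)/C(OS(=O)(=O)C(F)(F)F)=C/C/C(C)=C/C[C@H](O[Si](C)(C)C(C)(C)C)[C@@]1(C)O[C@H]1C=O | intermediate
19 | (1(10)E,7Z)-(3S,4S,5S,6R)-3-[(tert-butyldimethylsilyl)oxy]-4,5-epoxygermacra-1(10),7-dien-6-ol | CC(C)(C)[Si](C)(C)O[C@H]1C/C=C(\C)C/C=C(/C(C)C)[C@@H](O)[C@@H]2O[C@]12C | intermediate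
20 | (1(10)E)-(3S,4S,5S,6R,7S)-3-[(tert-butyldimethylsilyl)oxy]-4,5-epoxygermacr-1(10)-en-6-ol | CC(C)(C)[Si](C)(C)O[C@H]1C/C=C(\C)CC[C@@H](C(C)C)[C@@H](O)[C@@H]2O[C@]12C | intermediate
21 | (1(10)E)-(3S,4S,5S,6R,7S)-3-[(tert-butyldimethylsilyl)oxy]-4,5-epoxygermacr-1(10)-en-6-yl acetate | CC(C)(C)[Si](C)(C)O[C@H]1C/C=C(\C)CC[C@@H](C(C)C)[C@@H](OC(C)=O)[C@@H]2O[C@]12C | intermediate
22 | (1(10)E)-(3S,4R,5S,6R,7S)-6-acetoxy-4,5-epoxygermacr-1(10)-en-3-ol | O[C@H]1C/C=C(\C)CC[C@@H](C(C)C)[C@@H](OC(C)=O)[C@@H]2O[C@]12C | intermediate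
23 | angelic acid, (Z)-2-methylbut-2-enoic acid | C/C=C(/C)C(=O)O | starting material
24 | (Z)-2-methylbut-2-enoic 2,4,6-trichlorobenzoic anhydride | C/C=C(/C)C(=O)OC(=O)c1c(Cl)cc(Cl)cc1Cl | intermediate
25 | (1(10)E)-(3S,4R,5S,6R,7S)-6-acetoxy-4,5-epoxygermacr-1(10)-en-3-yl (Z)-2-methylbut-2-enoate | C/C=C(/C)C(=O)O[C@H]1C/C=C(\C)CC[C@@H](C(C)C)[C@@H](OC(C)=O)[C@@H]2O[C@]12C | target

## Step count and risks

Total step count: 17. Longest linear sequence: 16 steps (1 to 25 through steps 1, 2 and 4–17; step 3 is a one-step branch).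

Steps most likely to fail:

1. Step 13 (key step). The alkenylchromium species may add to the other face of the aldehyde, so that the C6 epimer forms. The fallback sets C6 by SN2 inversion instead of by face selection. It sets out from 18: the closure under the same dilution is taken through to the C6-epimeric macrocyclic carbinol F1. Mitsunobu reaction of F1 (4-nitrobenzoic acid, PPh3, diisopropyl azodicarboxylate, toluene, 0 °C to rt) should give the inverted 6R 4-nitrobenzoate F2. K2CO3 in MeOH then releases the 6R carbinol, and the route is rejoined at 19.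

2. Step 4. Enantiofacial discrimination by the chiral chromium complex may be poor with this unbranched, β,γ-unsaturated aldehyde. The fallback sets C3 by catalytic ketone reduction. It sets out from 4 and 6: ligand-free coupling (CrCl2, NiCl2 cat., DMF, rt) gives the racemic allylic alcohol F3. Dess–Martin oxidation (NaHCO3, CH2Cl2, 0 °C) gives the Z-enone F4. Corey–Bakshi–Shibata reduction ((R)-2-methyl-CBS-oxazaborolidine cat., catecholborane, toluene, −78 °C; alkenyl as the large group) should return the S alcohol, and the route is rejoined at 7.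

3. Step 17. The angeloyl group may isomerise from Z to E (tiglate) during activation, or acylation of the hindered C3 alcohol may be sluggish. The fallback builds the Z double bond on the ester. It sets out from 22: esterification with 2-[bis(2,2,2-trifluoroethoxy)phosphoryl]propanoic acid (DCC, DMAP cat., CH2Cl2) gives the phosphonate ester F5. Still–Gennari olefination of F5 (KN(SiMe3)2, 18-crown-6, THF, −78 °C, then acetaldehyde) should give the Z-2-methylbut-2-enoate, and the route is rejoined at 25.

## Further compounds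

F1 | step 13 | (1(10)E,7Z)-(3S,4S,5S,6S)-3-[(tert-butyldimethylsilyl)oxy]-4,5-epoxygermacra-1(10),7-dien-6-ol (C6 epimer of 19) | CC(C)(C)[Si](C)(C)O[C@H]1C/C=C(\C)C/C=C(/C(C)C)[C@H](O)[C@@H]2O[C@]12C
F2 | step 13 | (1(10)E,7Z)-(3S,4S,5S,6R)-3-[(tert-butyldimethylsilyl)oxy]-4,5-epoxygermacra-1(10),7-dien-6-yl 4-nitrobenzoate | CC(C)(C)[Si](C)(C)O[C@H]1C/C=C(\C)C/C=C(/C(C)C)[C@@H](OC(=O)c3ccc(cc3)[N+](=O)[O-])[C@@H]2O[C@]12C
F3 | step 4 | racemic (2Z)-1-[(tert-butyldimethylsilyl)oxy]-3,7-dimethylocta-2,6-dien-4-ol | CC(C)=CCC(O)/C(C)=C\CO[Si](C)(C)C(C)(C)C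
F4 | step 4 | (2Z)-1-[(tert-butyldimethylsilyl)oxy]-3,7-dimethylocta-2,6-dien-4-one | CC(C)=CCC(=O)/C(C)=C\CO[Si](C)(C)C(C)(C)C
F5 | step 17 | (1(10)E)-(3S,4R,5S,6R,7S)-6-acetoxy-4,5-epoxygermacr-1(10)-en-3-yl 2-[bis(2,2,2-trifluoroethoxy)phosphoryl]propanoate (both epimers at the phosphonate carbon) | CC(C(=O)O[C@H]1C/C=C(\C)CC[C@@H](C(C)C)[C@@H](OC(C)=O)[C@@H]2O[C@]12C)P(=O)(OCC(F)(F)F)OCC(F)(F)F
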